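The data stem from a simulated flask for substances that don't exist; noise was put on by code.

in all of them: coupling partner 0.168 M

| run | solid substrate | remark | time |
|---|---|---|---|
| red | 0.019 M | run made earlier |  |
| ochre | 0.20 M | run made earlier |  |
| autumn | 0.015 M |  | 4.0 min |
| spring | 0.050 M |  | 4.0 min |
| midnight | 0.15 M |  | 4.0 min |

| run | time / min | target / % |
|---|---|---|
| red | 0.833 | 7 |
| red | 1.50 | 10 |
| red | 2.50 | 20 |
| red | 3.00 | 26 |
| red | 4.00 | 33 |
| ochre | 0.333 | 0 |
| ochre | 1.00 | 3 |
| ochre | 2.00 | 3 |
| ochre | 3.00 | 3 |
| ochre | 4.00 | 9 |

(standard deviation of a reading: 1.5 percentage points)

- [target] at the end for autumn, spring, midnight, in this order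
- the course of these numbers from the first flask to the last (falls, then rises / falls all the way / rises, then falls / hardly changes / rises all the way)

- as a solid, counted per litre of solution: solid substrate
- at the start none of the solid substrate is in solution
- a step back or a flat step of under half a percent of the largest counts as no turn
- "hardly changes" means that all values lie within two and a half points (for a concentration: within two and a half percent of the largest)
- a step back or a flat step of under half a percent of the largest counts as no turn

1. Ochre's last reading is 9% of its charge at 4.00 min, against 33% for red, although ochre holds ten times red's charge. So between these two flasks the percent falls with the charge, and we need a scale for that fall.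

2. The zero of the scale is a flask in which the charge makes no difference to the percent. We take red as that case. Its readings summed over their times give a straight-line share of 32.5% at 4.0 min.

3. The opposite extreme is a flask whose amount of target no longer depends on the charge, a ceiling. The same sum on ochre gives 0.0139 M at 4.0 min. This is a rough reading, since the scatter is 1.5 percentage points on readings of 3%.

4. The two lines meet at the crossing charge, the ceiling amount divided by red's share: 0.0429 M. Above it, in our two-line picture, with this coupling partner and at this time, the percent is the share times the crossing charge over the charge.

5. Autumn's charge is smaller than the crossing charge, so we reckon 0.00487 M. Spring's charge is larger, at 1.16 times it, and midnight's is larger still. We put both at the ceiling, so the row rises and then stays flat, with no turn.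

The forecast gives 0.005 M, 0.0138 M and 0.0145 M, rises all the way, holding that “the solution is saturated and the rate is capped”.

The flasks give 0.00460 M, 0.0149 M and 0.0149 M: rises all the way.

    starting material + coupling partner → target, rate k1*[starting material]^1.5*[coupling partner] (k = 0.0918 M⁻¹·⁵ s⁻¹)
    solid substrate ⇌ starting material, rate k2*(cs2 - [starting material]) while solid is left; crystals form when [starting material] > cs2 (solubility = 50.0 mM, k = 0.00842 s⁻¹)

Spring's charge is 1.16 times the crossing charge, and its solid substrate goes from 34.0% of the charge at 2.00 min to 0% at 4.00 min. Midnight's charge is 3.49 times the crossing charge, and the share times the crossing charge over that charge gives 9.29%. Midnight's target stands at 9.93% of its charge at 4.00 min, with 66.4% of the charge still solid.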